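## Retrosynthetic overview

1. Target 24 ⇐ diallyl compound 21 by twofold cross-metathesis; 21 ⇐ dibromide 18 + allyltributylstannane 19 by radical allylation at C1 and C3 (bonds C1–CH2 and C3–CH2, no ring closed).
2. Feature used: in the 6-oxabicyclo[3.2.1]octane-7,8-dione cage the two prenyl-bearing carbons are the bridgehead C1 (between lactone carbonyl C7 and ketone C8) and the methine C3 (beside the gem-dimethyl carbon C4). Neither can be an enolate carbon, both are good radical sites, and the O6–C7 bridge lies 1,3-diaxial over one face of C3.
3. 18 ⇐ 3,3-dibromo dione 17 by bromine-transfer 6-endo radical cyclisation (C1–C2 bond), which closes the carbocycle C1–C2–C3–C4–C5–C8 as the second ring.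
4. 17 ⇐ hydroxy keto ester 10 by O-malonylation, Dieckmann closure of the lactone ring O6–C7–C1–C8–C5 (the first ring), loss of the ester group and dibromination.
5. 10 ⇐ diazo keto ester 2 + (R)-allylic alcohol 4 by rhodium-carbenoid O–H insertion, Claisen rearrangement and α-ketol shift (sets C5), then ozonolysis and methylenation.

Key step: step 11

Assumption: the sense of chirality transfer in step 3 is derived from a chair Claisen transition state of the (Z)-enol and a suprafacial ketol shift through the syn-periplanar O–C–C=O conformer; should the shift run through the anti conformer, the (S)-alcohol from the enantiomeric reduction catalyst is used and nothing else changes.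

## Route

Step 1
Reactants: 1 methyl 4-methyl-3-oxopentanoate
Product: 2 methyl 2-diazo-4-methyl-3-oxopentanoate
Conditions: 4-acetamidobenzenesulfonyl azide, Et3N, MeCN, 0 °C to 25 °C
Reagents that add atoms: 4-acetamidobenzenesulfonyl azide, CC(=O)Nc1ccc(cc1)S(=O)(=O)N=[N+]=[N-]
Why: Regitz diazo transfer: the doubly activated methylene of the β-keto ester is deprotonated by the amine and takes the diazo group from the sulfonyl azide; no stereocentre is involved.

Step 2
Reactants: 3 mesityl oxide
Product: 4 (2R)-4-methylpent-3-en-2-ol
Conditions: (S)-Me-CBS oxazaborolidine [(3aS)-1-methyl-3,3-diphenyltetrahydro-1H,3H-pyrrolo[1,2-c][1,3,2]oxazaborole, 10 mol %], catecholborane, PhMe, −78 °C; aq. NaOH work-up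
Reagents that add atoms: none
Why: Corey–Bakshi–Shibata reduction: the ketone binds the oxazaborolidine with the 2-methylprop-1-enyl group as the large and methyl as the small substituent, so the (S)-catalyst should deliver hydride to the face that gives the (R)-carbinol, and catecholborane at low temperature leaves the trisubstituted alkene untouched.

Step 3
Reactants: 2 methyl 2-diazo-4-methyl-3-oxopentanoate; 4 (2R)-4-methylpent-3-en-2-ol
Product: 7 methyl (2R,4E)-2-hydroxy-3,3-dimethyl-2-(2-methylpropanoyl)hex-4-enoate, via enol ether 5 (not isolated), via hydroxy keto ester 6 (not isolated)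
Conditions: Rh2(OAc)4 (1 mol %), 4 (1.1 equiv), PhH, 80 °C, slow addition of 2; then BF3·OEt2, 25 °C
Reagents that add atoms: none
Why: Rhodium-carbenoid O–H insertion gives the (Z)-enol ether 5, which undergoes a Claisen rearrangement through a chair with the carbinol methyl equatorial (the axial alternative clashes with the cis methyl of the trisubstituted alkene), transferring the carbinol configuration to C3 of 6 and creating the CMe2 quaternary carbon and the E-alkene; the BF3-promoted α-ketol shift then moves the tertiary allylic group suprafacially to the neighbouring ketone carbon, which places the carbinol stereocentre (future C5) between the ester and the isobutyryl ketone.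

Step 4
Reactants: 7 methyl (2R,4E)-2-hydroxy-3,3-dimethyl-2-(2-methylpropanoyl)hex-4-enoate
Product: 9 methyl (2R)-2-hydroxy-3,3-dimethyl-2-(2-methylpropanoyl)-4-oxobutanoate, via ozonide 8 (not isolated)
Conditions: O3, CH2Cl2, −78 °C; then PPh3, −78 °C to 25 °C
Reagents that add atoms: ozone, [O-][O+]=O
Why: Ozonolysis with reductive work-up cleaves the only C=C bond; the aldehyde formed has a quaternary α-carbon and cannot enolise, and the tertiary carbinol stereocentre is not touched.

Step 5
Reactants: 9 methyl (2R)-2-hydroxy-3,3-dimethyl-2-(2-methylpropanoyl)-4-oxobutanoate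
Product: 10 methyl (2R)-2-hydroxy-3,3-dimethyl-2-(2-methylpropanoyl)pent-4-enoate
Conditions: Zn, CH2Br2, TiCl4, THF/CH2Cl2, 0 °C to 25 °C
Reagents that add atoms: dibromomethane, BrCBr
Why: Lombardo methylenation: the non-basic zinc/titanium methylene reagent should react with the aldehyde much faster than with the hindered ketone or the ester and, unlike a phosphorus ylide, does not generate a free alkoxide that could trigger retro-aldol cleavage or an acyloin shift at the stereocentre.

Step 6
Reactants: 10 methyl (2R)-2-hydroxy-3,3-dimethyl-2-(2-methylpropanoyl)pent-4-enoate; 11 3-tert-butoxy-3-oxopropanoic acid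
Product: 12 1-tert-butyl 3-[(2R)-1-methoxy-3,3-dimethyl-2-(2-methylpropanoyl)-1-oxopent-4-en-2-yl] propanedioate
Conditions: 11 (2 equiv), N,N'-dicyclohexylcarbodiimide (2 equiv), CH2Cl2, 0 °C to 25 °C, no amine base
Reagents that add atoms: none
Why: Carbodiimide activation of a malonic half ester proceeds through tert-butoxycarbonylketene (ketene acylation), which esterifies even crowded tertiary alcohols under neutral conditions, so the α-hydroxy β-keto ester should be acylated without an acyloin shift.

Step 7
Reactants: 12 1-tert-butyl 3-[(2R)-1-methoxy-3,3-dimethyl-2-(2-methylpropanoyl)-1-oxopent-4-en-2-yl] propanedioate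
Product: 13 tert-butyl (5S)-4-hydroxy-5-(2-methylbut-3-en-2-yl)-5-(2-methylpropanoyl)-2-oxo-2,5-dihydrofuran-3-carboxylate
Conditions: KOtBu (2.2 equiv), THF, 0 °C to 25 °C; then 1 M HCl
Reagents that add atoms: none
Why: Lacey–Dieckmann condensation: the stabilised malonate anion adds only reversibly to the hindered isobutyryl ketone but displaces methoxide from the ester irreversibly, because the 3-acyl tetronate is deprotonated at once, and this closes the lactone ring O6–C7–C1–C8–C5; a plain acetate would need a hard lithium enolate that is expected to attack the ketone and shift the acyl group, hence the malonate.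

Step 8
Reactants: 13 tert-butyl (5S)-4-hydroxy-5-(2-methylbut-3-en-2-yl)-5-(2-methylpropanoyl)-2-oxo-2,5-dihydrofuran-3-carboxylate
Product: 15 (5S)-4-hydroxy-5-(2-methylbut-3-en-2-yl)-5-(2-methylpropanoyl)furan-2(5H)-one, via carboxylic acid 14 (not isolated)
Conditions: CF3CO2H/CH2Cl2 (1:3), 25 °C; evaporate; PhMe, 80 °C
Reagents that add atoms: none
Why: Acidolysis of the tert-butyl ester gives the vinylogous β-keto acid 14, which should lose CO2 on warming (decarboxylation), while the vinyl group on a quaternary carbon and the C5 stereocentre, which has no α-hydrogen, are inert to the acid.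

Step 9
Reactants: 15 (5S)-4-hydroxy-5-(2-methylbut-3-en-2-yl)-5-(2-methylpropanoyl)furan-2(5H)-one
Product: 17 (5R)-3,3-dibromo-5-(2-methylbut-3-en-2-yl)-5-(2-methylpropanoyl)oxolane-2,4-dione, via monobromide 16 (not isolated)
Conditions: N-bromosuccinimide (2.1 equiv), CH2Cl2, 0 °C, dark; used at once
Reagents that add atoms: N-bromosuccinimide, O=C1CCC(=O)N1Br
Why: Twofold electrophilic α-bromination of the tetronic acid enol: the enol carbon is far more nucleophilic than the monosubstituted alkene, which has no allylic hydrogen for radical bromination, so both bromine atoms should go to the carbon that becomes C1.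

Step 10
Reactants: 17 (5R)-3,3-dibromo-5-(2-methylbut-3-en-2-yl)-5-(2-methylpropanoyl)oxolane-2,4-dione
Product: 18 (1S,3R,5R)-1,3-dibromo-4,4-dimethyl-5-(2-methylpropanoyl)-6-oxabicyclo[3.2.1]octane-7,8-dione
Conditions: Et3B (0.2 equiv), trace air, PhMe (0.02 M), 0 °C to 25 °C
Reagents that add atoms: none
Why: Bromine atom-transfer radical cyclisation: an ethyl radical takes one bromine, the planar dicarbonyl radical at C1 adds to the terminal alkene carbon C2 in the 6-endo mode (favoured by the ketone C8 inside the forming ring, by the quaternary C4 that hinders 5-exo attack at C3 and by the strain of the [2.2.1] alternative), which closes the carbocycle C1–C2–C3–C4–C5–C8, and the C3 radical takes bromine from 17 to carry the chain; C1 is fixed by C5 because the three-carbon bridge can span only one face of the lactone ring, and the configuration of the C3 bromide is immaterial.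

Step 11
Reactants: 18 (1S,3R,5R)-1,3-dibromo-4,4-dimethyl-5-(2-methylpropanoyl)-6-oxabicyclo[3.2.1]octane-7,8-dione; 19 allyltributylstannane
Product: 21 (1R,3R,5R)-4,4-dimethyl-5-(2-methylpropanoyl)-1,3-di(prop-2-en-1-yl)-6-oxabicyclo[3.2.1]octane-7,8-dione, via monoallyl bromide 20 (not isolated)
Conditions: 19 (8 equiv, at least 2 M), azobisisobutyronitrile (0.2 equiv, two portions), degassed PhH, 80 °C; KF work-up
Reagents that add atoms: none
Why: Tributyltin radicals generated in the azo-initiated chain abstract bromine first from C1, whose C–Br bond is weakened by the C7 and C8 carbonyls, and then from C3; each carbon radical adds to the CH2 terminus of 19 and β-scission of the C–Sn bond releases the allyl group and the chain-carrying tin radical, forming the C1–allyl and C3–allyl bonds. This is the Keck radical allylation, a known reaction of secondary alkyl bromides and of bridgehead halides flanked by carbonyl groups; no ring is closed. Because a radical at C1 can stay pyramidal and need not overlap with the neighbouring carbonyls, the anti-Bredt restriction that rules out enolate chemistry at this bridgehead does not apply, and the configuration at C1 is dictated by the cage. C3 is the only new stereocentre and is set by the substrate: O6 and C7, held axially on C5 and C1, cover one face of the flat C3 radical, so the stannane should approach from the opposite, equatorial side and the allyl group should end up anti to the lactone bridge, and both C3 epimers of the bromide converge on this product. The step needs intermolecular allyl transfer to outrun the unimolecular escapes of the C3 radical (β-scission of the C1–C2 or C4–C5 bond, 1,5-hydrogen shift from the isobutyryl methine), which the large excess of stannane at high concentration is meant to secure. Cyclisation of either radical onto the allyl group already in place is ruled out because the two 1,3-related exocyclic positions are both equatorial and cannot be bridged.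

Step 12
Reactants: 21 (1R,3R,5R)-4,4-dimethyl-5-(2-methylpropanoyl)-1,3-di(prop-2-en-1-yl)-6-oxabicyclo[3.2.1]octane-7,8-dione; 22 2-methylbut-2-ene
Product: 24 (1R,3R,5R)-4,4-dimethyl-1,3-bis(3-methylbut-2-en-1-yl)-5-(2-methylpropanoyl)-6-oxabicyclo[3.2.1]octane-7,8-dione, via monoprenyl compound 23 (not isolated)
Conditions: second-generation Grubbs catalyst (10 mol %), 22/CH2Cl2 (1:1), 40 °C, sealed tube
Reagents that add atoms: none
Why: Olefin cross-metathesis with 2-methylbut-2-ene in large excess should convert each terminal allyl group into a prenyl group with loss of propene, the less hindered C3 allyl group reacting first, and ring-closing metathesis is excluded because the two equatorial allyl groups cannot reach each other; no stereocentre is affected.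

## Compound list

1 | methyl 4-methyl-3-oxopentanoate | CC(C)C(=O)CC(=O)OC | starting material
2 | methyl 2-diazo-4-methyl-3-oxopentanoate | CC(C)C(=O)C(=[N+]=[N-])C(=O)OC | intermediate
3 | mesityl oxide (4-methylpent-3-en-2-one) | CC(C)=CC(C)=O | starting material
4 | (2R)-4-methylpent-3-en-2-ol | C[C@@H](O)C=C(C)C | intermediate
5 | methyl (2Z)-3-hydroxy-4-methyl-2-{[(2R)-4-methylpent-3-en-2-yl]oxy}pent-2-enoate | COC(=O)/C(O[C@H](C)C=C(C)C)=C(/O)C(C)C | intermediate
6 | methyl (3S,5E)-3-hydroxy-4,4-dimethyl-2-oxo-3-(propan-2-yl)hept-5-enoate | C/C=C/C(C)(C)[C@@](O)(C(C)C)C(=O)C(=O)OC | intermediate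
7 | methyl (2R,4E)-2-hydroxy-3,3-dimethyl-2-(2-methylpropanoyl)hex-4-enoate | C/C=C/C(C)(C)[C@](O)(C(=O)OC)C(=O)C(C)C | intermediate
8 | methyl (2R)-2-hydroxy-3-methyl-3-(5-methyl-1,2,4-trioxolan-3-yl)-2-(2-methylpropanoyl)butanoate (ozonide, mixture at the ring carbons) | CC1OOC(O1)C(C)(C)[C@](O)(C(=O)OC)C(=O)C(C)C | intermediate
9 | methyl (2R)-2-hydroxy-3,3-dimethyl-2-(2-methylpropanoyl)-4-oxobutanoate | O=CC(C)(C)[C@](O)(C(=O)OC)C(=O)C(C)C | intermediate
10 | methyl (2R)-2-hydroxy-3,3-dimethyl-2-(2-methylpropanoyl)pent-4-enoate | C=CC(C)(C)[C@](O)(C(=O)OC)C(=O)C(C)C | intermediate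
11 | 3-tert-butoxy-3-oxopropanoic acid (mono-tert-butyl malonate) | CC(C)(C)OC(=O)CC(=O)O | starting material
12 | 1-tert-butyl 3-[(2R)-1-methoxy-3,3-dimethyl-2-(2-methylpropanoyl)-1-oxopent-4-en-2-yl] propanedioate | C=CC(C)(C)[C@](OC(=O)CC(=O)OC(C)(C)C)(C(=O)OC)C(=O)C(C)C | intermediate
13 | tert-butyl (5S)-4-hydroxy-5-(2-methylbut-3-en-2-yl)-5-(2-methylpropanoyl)-2-oxo-2,5-dihydrofuran-3-carboxylate | C=CC(C)(C)[C@]1(C(=O)C(C)C)OC(=O)C(C(=O)OC(C)(C)C)=C1O | intermediate
14 | (5S)-4-hydroxy-5-(2-methylbut-3-en-2-yl)-5-(2-methylpropanoyl)-2-oxo-2,5-dihydrofuran-3-carboxylic acid | C=CC(C)(C)[C@]1(C(=O)C(C)C)OC(=O)C(C(=O)O)=C1O | intermediate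
15 | (5S)-4-hydroxy-5-(2-methylbut-3-en-2-yl)-5-(2-methylpropanoyl)furan-2(5H)-one | C=CC(C)(C)[C@]1(C(=O)C(C)C)OC(=O)C=C1O | intermediate
16 | (5S)-3-bromo-4-hydroxy-5-(2-methylbut-3-en-2-yl)-5-(2-methylpropanoyl)furan-2(5H)-one | C=CC(C)(C)[C@]1(C(=O)C(C)C)OC(=O)C(Br)=C1O | intermediate
17 | (5R)-3,3-dibromo-5-(2-methylbut-3-en-2-yl)-5-(2-methylpropanoyl)oxolane-2,4-dione | C=CC(C)(C)[C@]1(C(=O)C(C)C)OC(=O)C(Br)(Br)C1=O | intermediate
18 | (1S,3R,5R)-1,3-dibromo-4,4-dimethyl-5-(2-methylpropanoyl)-6-oxabicyclo[3.2.1]octane-7,8-dione (C3 epimer with bromine anti to the O6–C7 bridge shown; the other epimer serves equally) | Br[C@@H]1C[C@@]2(Br)C(=O)O[C@](C(=O)C(C)C)(C2=O)C1(C)C | intermediate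
19 | allyltributylstannane (tributyl(prop-2-en-1-yl)stannane) | C=CC[Sn](CCCC)(CCCC)CCCC | starting material
20 | (1R,3R,5R)-3-bromo-4,4-dimethyl-5-(2-methylpropanoyl)-1-(prop-2-en-1-yl)-6-oxabicyclo[3.2.1]octane-7,8-dione (C3 epimer as in 18) | Br[C@@H]1C[C@@]2(CC=C)C(=O)O[C@](C(=O)C(C)C)(C2=O)C1(C)C | intermediate
21 | (1R,3R,5R)-4,4-dimethyl-5-(2-methylpropanoyl)-1,3-di(prop-2-en-1-yl)-6-oxabicyclo[3.2.1]octane-7,8-dione | C=CC[C@@H]1C[C@@]2(CC=C)C(=O)O[C@](C(=O)C(C)C)(C2=O)C1(C)C | intermediate
22 | 2-methylbut-2-ene | CC=C(C)C | starting material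
23 | (1R,3R,5R)-4,4-dimethyl-3-(3-methylbut-2-en-1-yl)-5-(2-methylpropanoyl)-1-(prop-2-en-1-yl)-6-oxabicyclo[3.2.1]octane-7,8-dione | CC(C)=CC[C@@H]1C[C@@]2(CC=C)C(=O)O[C@](C(=O)C(C)C)(C2=O)C1(C)C | intermediate
24 | (1R,3R,5R)-4,4-dimethyl-1,3-bis(3-methylbut-2-en-1-yl)-5-(2-methylpropanoyl)-6-oxabicyclo[3.2.1]octane-7,8-dione | CC(C)=CC[C@@H]1C[C@@]2(CC=C(C)C)C(=O)O[C@](C(=O)C(C)C)(C2=O)C1(C)C | target

## Step count and risks

Total step count: 12.
Longest linear sequence: 11 steps (step 1 or step 2, then steps 3 to 12).

Steps most likely to fail: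

**Step 11 (key step).** Allyl transfer to the crowded C3 radical may be slower than its ring-opening β-scission or its 1,5-hydrogen shift, or approach from the bridge side may compete, eroding yield or the C3 configuration. The fallback sets out from dibromide 18. Only the bridgehead is allylated under radical conditions (19, 1.1 equiv, Et3B/air, 0 °C), since the doubly activated C1–Br bond should react far faster than the neopentyl-type C3–Br bond, and monoallyl bromide 20 is isolated. The C3–allyl bond is then made by nickel-catalysed cross-electrophile coupling of 20 with allyl methyl carbonate (NiBr2(MeOCH2CH2OMe), 4,4'-di-tert-butyl-2,2'-bipyridine, Zn, N,N-dimethylacetamide, 25 °C). There the C3 radical is captured by the metal instead of an alkene, and face selection rests on the same shielding by the bridge. The route is rejoined at 21.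

**Step 3.** The Claisen step must join two fully substituted carbons, so tautomerisation of the enol to the plain O–H insertion product may outrun it. The Lewis acid may also ionise the tertiary allylic group instead of shifting it, with loss of configuration. The fallback sets out from diazo ester 2. Oxidation with dimethyldioxirane (acetone, 0 °C) should give methyl 4-methyl-2,3-dioxopentanoate F1. An indium-mediated Barbier reaction with 1-bromo-3-methylbut-2-ene (THF/H2O) attacks the central, most electrophilic carbonyl through the γ-carbon and should give racemic methyl 2-hydroxy-3,3-dimethyl-2-(2-methylpropanoyl)pent-4-enoate F2. The enantiomers are separated by preparative chromatography on a chiral stationary phase; the (R)-enantiomer is compound 10, where the route is rejoined, and steps 2 to 5 are no longer needed.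

**Step 10.** The bromine-transfer chain may be short because triethylborane can also reduce the dibromide, and ring-opening of the cyclised radical or loss of the bridgehead bromine may compete. The fallback sets out from tetronic acid 15. Tsuji–Trost C-allylation with allyl acetate and Pd(PPh3)4 (zerovalent palladium, THF) should give (5S)-4-hydroxy-5-(2-methylbut-3-en-2-yl)-5-(2-methylpropanoyl)-3-(prop-2-en-1-yl)furan-2(5H)-one F3. One equivalent of N-bromosuccinimide should give (5R)-3-bromo-5-(2-methylbut-3-en-2-yl)-5-(2-methylpropanoyl)-3-(prop-2-en-1-yl)oxolane-2,4-dione F4. Heating F4 with excess 19 and azobisisobutyronitrile in benzene generates the C1 radical with its allyl group already in place; it should close the six-membered ring 6-endo, and the C3 radical takes its allyl group from the stannane. This needs neither a bromine-transfer chain nor a bridgehead bromide, and the route is rejoined at 21.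

Further compounds
F1 | step 3 | methyl 4-methyl-2,3-dioxopentanoate | CC(C)C(=O)C(=O)C(=O)OC
F2 | step 3 | racemic methyl 2-hydroxy-3,3-dimethyl-2-(2-methylpropanoyl)pent-4-enoate | C=CC(C)(C)C(O)(C(=O)OC)C(=O)C(C)C
F3 | step 10 | (5S)-4-hydroxy-5-(2-methylbut-3-en-2-yl)-5-(2-methylpropanoyl)-3-(prop-2-en-1-yl)furan-2(5H)-one | C=CC(C)(C)[C@]1(C(=O)C(C)C)OC(=O)C(CC=C)=C1O
F4 | step 10 | (5R)-3-bromo-5-(2-methylbut-3-en-2-yl)-5-(2-methylpropanoyl)-3-(prop-2-en-1-yl)oxolane-2,4-dione (both C3 epimers) | C=CC(C)(C)[C@]1(C(=O)C(C)C)OC(=O)C(Br)(CC=C)C1=O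
F0 | step 11 | none | none
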